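## Structural features

The target is a cyclopent-3-ene (ring carbons C1–C5). C1 is fully substituted and carries a tertiary hydroxyl and an undecanoyl chain (C1′ carbonyl, C2′–C11′ alkyl). It is flanked by the two acetoxy-bearing allylic carbons C2 and C5, which are joined through the C3=C4 cis-alkene. The three stereocentres C5–C1–C2 are contiguous: the two acetoxy groups are cis to each other and the hydroxyl is trans to both, so the acyl chain shares a ring face with the two esters. A mirror plane runs through C1, C1′ and the midpoint of C3=C4, so the compound is meso, C1 is pseudoasymmetric, and only relative configuration has to be controlled. The fragile elements are the two allylic esters (ionisation, acyl migration to the tertiary hydroxyl), the tertiary α-ketol C1(OH)–C1′(=O) (acyloin shift), and the β-oxygenated ketone array C1′(=O)–C1–C2(O), which can open by retro-aldol cleavage once C2–O is a free hydroxyl and base is present. The real difficulty is C1. A carbon nucleophile adding to a cis-2,5-dioxygenated cyclopent-3-enone would enter anti to the two oxygens and give the wrong epimer, so the oxygen, not the carbon, must reach C1 from the open face. The key step uses the fact that C1 and C1′ form an α-hydroxy ketone. In an exocyclic allene C1=C1′=C2′ the two π faces of C1=C1′ are the two faces of the cyclopentene, so oxygen transfer anti to the ring oxygens sets C1, and the C1′=C2′ bond is the latent carbonyl.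

## Logic of the disconnections

**16 ⇒ 15.** The two acetyl C–O bonds on the C2 and C5 oxygens are cut first. Esters would not survive the acetylide, palladium hydride or fluoride chemistry used earlier, and nothing else is left to build, so they go on last. This reduces 16 to 15 with all three hydroxyls free. The forward step must acylate only the two secondary allylic hydroxyls, leave the hindered tertiary one, and use no base able to cleave C1–C2 by retro-aldol reaction.

**15 ⇒ 14.** The two O–Si bonds are cut. Bulky silyl ethers are chosen because they steer the key step, are inert to organolithium reagents, zerovalent palladium and dioxirane, and can be removed without base. The forward cleavage must be non-basic and must not ionise the allylic C–O bonds.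

**14 ⇒ 10 (key).** The C1–O bond of the tertiary hydroxyl and the C1′=O bond are cut and C2′ gives up one hydrogen, which uncovers the exocyclic allene of 10; in the forward direction 11, 12 and 13 lie in between. This is the disconnection that brings oxygen to C1 last and from outside the ring. The quaternary stereocentre becomes a planar carbon and the whole acyl chain is traced to a C11 alkyne. The forward step needs oxygen transfer to C1=C1′ from the face away from the silyloxy groups. The substituent on C2′ of an allene stands over one face of the C1=C1′ bond, so the two allene diastereomers cannot be assumed to behave alike. Compound 10 is therefore specified as the diastereomer with the nonyl group on the silyloxy face, so that ring substituents and chain shield the same face.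

**10 ⇒ 9.** The C2′–H bond is cut and a C1–O bond to a leaving group is restored (SN2′ hydride retron). This turns the allene axis into a tetrahedral carbinol centre that a carbonyl addition can set. The forward hydride delivery must be anti-stereospecific and must stop at the allene.

**9 ⇒ 5 + 6.** The C1–C1′ bond and the O–C bond of the carbonate are cut. This is the only C–C bond not already present in a starting material, and it divides the molecule into ring 5 and chain 6. The addition must outrun enolisation of the β,γ-unsaturated ketone and must come from the face anti to the two α-silyloxy groups. That places the carbinol oxygen on the silyloxy face, which is what the anti SN2′ step needs to put the nonyl group on that face.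

**5 ⇒ 4.** The C1=O bond is traced back to a C1=CMe2 bond. The isopropylidene group is a masked carbonyl that arrives with the fulvene. The forward cleavage must choose the tetrasubstituted exocyclic alkene over the C3=C4 ring alkene.

**4 ⇒ 3.** The two O–Si bonds are cut; the forward step is a routine silylation of two secondary allylic hydroxyls.

**3 ⇒ 1.** The C2–O and C5–O bonds are cut together, both oxygens coming from one molecule of dioxygen through 2. A suprafacial cycloaddition guarantees their cis relationship, and the ring, the C3=C4 alkene and C1 all come from 1. The O–O bond of 2 must be reduced at low temperature before 2 rearranges.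

## Other disconnections considered

**Alternative 1:** The cut is the ring bond C1–C2, which traces the five-membered ring to a four-membered one. The precursor is 4-(dodec-1-yn-1-yl)-4-hydroxycyclobut-2-en-1-one A2, the adduct of a C12 lithium acetylide to cyclobut-3-ene-1,2-dione A1. In the forward step Pd(O2CCF3)2 (divalent palladium) activates the alkyne of A2, the ring acyl carbon shifts to the proximal alkyne carbon with release of ring strain, and protonation of the vinylpalladium gives 2-undecylidenecyclopent-4-ene-1,3-dione A3.
- In its favour: the whole carbon skeleton, including C1–C1′, would be assembled in two C–C bond-forming operations, catalytically and without ozone or peroxides. On C–C bond construction this plan is better than the chosen one.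
- Against it here: A1 carries no alkoxy groups, is sensitive and would have to be prepared. A3 has every oxygenated carbon at the wrong level: C2 and C5 are ketones, C1 lacks its hydroxyl and C1′ its carbonyl.
- Turning the alkylidene into the ketol would pass through a 2-acyl-2-hydroxy-1,3-dione, which invites retro-Claisen cleavage. The two ring carbonyls would then have to be reduced from the face of the C1 hydroxyl in the presence of the side-chain ketone, with no built-in control element.
- Comparison: about five or six steps would follow A3, so the route would be no shorter than eight steps. All three relative configurations would be settled late by reagent control, whereas the chosen plan fixes the cis-diol by a cycloaddition and C1 by an open-face oxygen transfer.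

**Alternative 2:** The cut is the ring bond C2–C3 of an enone, leading to the acyclic methyl (Z)-3-(tert-butyldimethylsilyloxy)-2-hydroxy-5-iodo-2-(undec-1-yn-1-yl)pent-4-enoate A4. In the forward step iodine–lithium exchange with t-BuLi gives a (Z)-vinyllithium at C3, which attacks the ester carbon in a 5-exo-trig acyl substitution. The product is 4-(tert-butyldimethylsilyloxy)-5-hydroxy-5-(undec-1-yn-1-yl)cyclopent-2-en-1-one A5.
- In its favour: the C1/C5 relationship would be set in the open chain, for instance by syn-dihydroxylation of an alkene of defined geometry, and would not depend on the facial preference of an oxidant on a ring. On this point, and in avoiding ozone and dioxirane, the plan is the equal or the better of the chosen one. That A5 is racemic costs nothing, because the target is meso.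
- Against it here: the free tertiary hydroxyl next to the ester must be masked or deprotonated, t-BuLi can attack the ester, and the vinyllithium could expel the allylic silyloxy group.
- After A5 the C2 ketone must be reduced to a hydroxyl trans to the C1 hydroxyl, which hydroxyl-directed hydride delivery could do. The internal alkyne must then be hydrated with the carbonyl at C1′ and not C2′. That regiochemistry is not intrinsically controlled in a tertiary propargylic alcohol, and Meyer–Schuster rearrangement threatens under acidic conditions.
- Comparison: A4 needs about five or six steps and four or five follow A5, so the sequence is clearly longer. In the chosen plan the carbonyl can only arise at C1′, because the allene central carbon is the only one bonded to both oxygens of the spirodiepoxide.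

**Alternative 3:** Both ring bonds to C1 (C1–C2 and C1–C5) are cut, a (4+1) disconnection to 1-hydroxydodecan-2-one A6 and (Z)-but-2-enedial A7. In the forward step the magnesium enediolate of A6 adds through its hydroxylated carbon to one aldehyde of A7, re-enolises toward the same carbon and closes onto the second aldehyde. The product is 1-(1,2,5-trihydroxycyclopent-3-en-1-yl)undecan-1-one A8, which is identical with 15.
- In its favour: this is by far the shortest plan. One operation would reach the triol without protecting groups or redox adjustment and one acetylation would finish. In step and atom economy it is clearly better than the chosen plan, and the end game is the same.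
- Against it here: A7 isomerises to the E dial and hydrates or oligomerises readily, so it must be generated fresh. The enediolate of A6 is ambident (C1 against C3, O against C).
- The first adduct is a γ-hydroxy (Z)-enal that can close to a cyclic hemiacetal and hide the second aldehyde, and conjugate addition competes.
- The three relative configurations would be decided in a reversible aldol manifold, and the required isomer places the acyl chain cis to two hydroxyls, for which no thermodynamic preference is evident. The β-hydroxy ketone product can also revert or dehydrate under the same conditions.
- Comparison: the alternative relies on reversible polar additions organised by a chelate. The chosen plan uses a stereospecific cycloaddition and kinetically controlled oxygen transfer, with a named origin for each relative configuration, so it is the more predictable and the alternative the shorter.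

Key step: step 6

Remark on the chemistry: the target and all ring intermediates with cis oxygens are meso, so only relative configuration is planned; 12 and 13 are racemic and drawn as one enantiomer, and the diastereomer of allene 10 is fixed by its name because its SMILES line does not encode the axis.

## Route

Step 1
Reactants: 1 6,6-dimethylfulvene
Product: 3 cis-2-(propan-2-ylidene)cyclopent-4-ene-1,3-diol (meso), via fulvene endoperoxide 2 (not isolated)
Conditions: O2, hν (visible), rose bengal, CH2Cl2/MeOH, −78 °C; then thiourea in MeOH, −78 °C → rt
Reagents that add atoms: dioxygen, O=O
Why: Singlet oxygen adds across the ring diene of the fulvene in a suprafacial [4+2] cycloaddition, so both new C–O bonds lie on one ring face; thiourea reduces the O–O bond of the labile endoperoxide without touching either C–O bond, which fixes the cis relationship of the C2 and C5 oxygens.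

Step 2
Reactants: 3 cis-2-(propan-2-ylidene)cyclopent-4-ene-1,3-diol
Product: 4 cis-3,5-bis(tert-butyldimethylsilyloxy)-4-(propan-2-ylidene)cyclopent-1-ene (meso)
Conditions: TBSCl, imidazole, DMF, 0 °C → rt
Reagents that add atoms: tert-butyldimethylsilyl chloride, CC(C)(C)[Si](C)(C)Cl
Why: Imidazole-promoted silylation of two secondary allylic hydroxyls under non-acidic conditions, so the doubly allylic C–O bonds are not ionised and the configuration is untouched.

Step 3
Reactants: 4 cis-3,5-bis(tert-butyldimethylsilyloxy)-4-(propan-2-ylidene)cyclopent-1-ene
Product: 5 cis-2,5-bis(tert-butyldimethylsilyloxy)cyclopent-3-en-1-one (meso)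
Conditions: O3 (1 equiv, Sudan red 7B end point), CH2Cl2/MeOH, −78 °C; then Me2S, −78 °C → rt
Reagents that add atoms: ozone, [O-][O+]=O
Why: Ozonolysis with reductive work-up; electrophilic ozone should take the tetrasubstituted exocyclic alkene before the disubstituted ring alkene, and the primary ozonide should fragment with the carbonyl oxide on the acetone half, so that the ring ketone is released directly and the peroxidic co-product is reduced by Me2S.

Step 4
Reactants: 5 cis-2,5-bis(tert-butyldimethylsilyloxy)cyclopent-3-en-1-one; 6 1-undecyne
Product: 9 methyl cis-2,5-bis(tert-butyldimethylsilyloxy)-1-(undec-1-yn-1-yl)cyclopent-3-en-1-yl carbonate (carbonate oxygen cis to both silyloxy groups; meso), via lithium undec-1-yn-1-ide 7 (not isolated), via lithium tertiary alkoxide 8 (not isolated)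
Conditions: 6, n-BuLi, THF, −78 °C; then 5, −78 °C; then ClCO2Me, −78 → 0 °C
Reagents that add atoms: methyl chloroformate, COC(=O)Cl
Why: 1,2-Addition of a lithium acetylide to the ketone under steric approach control, anti to the two α-silyloxy groups, which places the carbinol oxygen on the silyloxy face; the lithium alkoxide is O-acylated in the same flask before silyl transfer can occur.

Step 5
Reactants: 9 methyl cis-2,5-bis(tert-butyldimethylsilyloxy)-1-(undec-1-yn-1-yl)cyclopent-3-en-1-yl carbonate
Product: 10 cis-3,5-bis(tert-butyldimethylsilyloxy)-4-(undec-1-en-1-ylidene)cyclopent-1-ene (allene diastereomer with the nonyl group on the silyloxy face; meso)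
Conditions: Pd2(dba)3·CHCl3 (cat.), PBu3, HCO2NH4, THF, rt → 40 °C
Reagents that add atoms: none
Why: Palladium-catalysed hydrogenolysis of a propargylic carbonate with formate: zerovalent palladium ionises the carbonate in an anti SN2′ sense to a σ-allenyl complex of divalent palladium, formate decarboxylates to the hydride, and reductive elimination puts hydrogen on C2′ where palladium stood, so the nonyl group should end on the face the carbonate left from, the silyloxy face.

Step 6
Reactants: 10 cis-3,5-bis(tert-butyldimethylsilyloxy)-4-(undec-1-en-1-ylidene)cyclopent-1-ene
Product: 14 1-[cis-2,5-bis(tert-butyldimethylsilyloxy)-1-hydroxycyclopent-3-en-1-yl]undecan-1-one (hydroxyl trans to both silyloxy groups; meso), via allene oxide 11 (not isolated), via spirodiepoxide 12 (not isolated), via α-iodo ketone 13 (not isolated)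
Conditions: DMDO (2.2 equiv), acetone/CH2Cl2, −40 → 0 °C; concentrate; Bu4NI, AcOH (1 equiv), THF, −20 °C; then Zn dust, AcOH, 0 °C → rt
Reagents that add atoms: dimethyldioxirane, CC1(C)OO1
Why: Dimethyldioxirane transfers oxygen in a concerted spiro transition state first to the more substituted C1=C1′ bond of the allene, whose two π faces are the two faces of the cyclopentene, giving allene oxide 11, and then to the enol-ether-like C1′=C2′ bond, giving spirodiepoxide 12; each oxirane closes by a [2+1] atom transfer and neither survives, so the step builds no ring. The closest known reaction type is the dioxirane oxidation of allenes to 1,4-dioxaspiro[2.2]pentanes followed by nucleophilic opening to α-substituted α′-hydroxy ketones. The only new stereocentre, C1, is set in the first transfer: the face carrying the two cis silyloxy groups is also the face occupied by the nonyl group on C2′ in this allene diastereomer, so the oxidant should approach from the opposite face and place the C1–O bond trans to both silyloxy groups. Iodide then attacks the unhindered secondary carbon C2′ of the strained spirocycle in an SN2 process, the C1′ alkoxide collapses to the ketone with cleavage of the C1′–O bond of the first oxirane, and the C1–O bond is kept with its configuration as the tertiary hydroxyl of 13. Zinc in acetic acid removes the α-iodine through the zinc enolate and protonation, which erases the C2′ stereocentre made in the second epoxidation, so the racemic intermediates 12 and 13 converge on the single meso ketol 14. The step needs selectivity for the allene over the C3=C4 alkene, which rests on the strain of the cumulene, the deactivation of the ring alkene by two allylic silyloxy groups, and a near-stoichiometric charge of oxidant at low temperature; it also needs opening at C2′ and not at C1, which the fully substituted, neopentyl-like C1 secures.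

Step 7
Reactants: 14 1-[cis-2,5-bis(tert-butyldimethylsilyloxy)-1-hydroxycyclopent-3-en-1-yl]undecan-1-one
Product: 15 1-(1,2,5-trihydroxycyclopent-3-en-1-yl)undecan-1-one (2,5-cis with the C1 hydroxyl trans to both; meso)
Conditions: HF·pyridine, pyridine/THF, 0 °C → rt
Reagents that add atoms: none
Why: Fluoride-driven Si–O cleavage in a buffered, weakly acidic medium; no basic species is present, so neither retro-aldol opening of the β-hydroxy ketone nor an α-ketol shift is triggered, and no C–O bond at a stereocentre is broken.

Step 8
Reactants: 15 1-(1,2,5-trihydroxycyclopent-3-en-1-yl)undecan-1-one
Product: 16 cis-2-hydroxy-2-undecanoylcyclopent-4-ene-1,3-diyl diacetate (hydroxyl trans to both acetoxy groups; meso; the target)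
Conditions: Ac2O, pyridine, CH2Cl2, 0 °C → rt
Reagents that add atoms: acetic anhydride, CC(=O)OC(C)=O
Why: Acylation of the two secondary allylic hydroxyls with acetic anhydride and pyridine; the tertiary hydroxyl, hindered and flanked by three substituted carbons, should not react without an acyl-transfer catalyst, and pyridine is too weak a base for retro-aldol cleavage.

## Compound list

1 | 6,6-dimethylfulvene | CC(C)=C1C=CC=C1 | starting material
2 | 7-(propan-2-ylidene)-2,3-dioxabicyclo[2.2.1]hept-5-ene (fulvene endoperoxide, not isolated) | CC(C)=C1[C@@H]2C=C[C@H]1OO2 | intermediate
3 | cis-2-(propan-2-ylidene)cyclopent-4-ene-1,3-diol (meso) | CC(C)=C1[C@@H](O)C=C[C@H]1O | intermediate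
4 | cis-3,5-bis(tert-butyldimethylsilyloxy)-4-(propan-2-ylidene)cyclopent-1-ene (meso) | CC(C)=C1[C@@H](O[Si](C)(C)C(C)(C)C)C=C[C@H]1O[Si](C)(C)C(C)(C)C | intermediate
5 | cis-2,5-bis(tert-butyldimethylsilyloxy)cyclopent-3-en-1-one (meso) | O=C1[C@@H](O[Si](C)(C)C(C)(C)C)C=C[C@H]1O[Si](C)(C)C(C)(C)C | intermediate
6 | 1-undecyne | CCCCCCCCCC#C | starting material
7 | lithium undec-1-yn-1-ide (not isolated) | CCCCCCCCCC#C[Li] | intermediate
8 | lithium cis-2,5-bis(tert-butyldimethylsilyloxy)-1-(undec-1-yn-1-yl)cyclopent-3-en-1-olate, oxygen cis to both silyloxy groups (not isolated) | CCCCCCCCCC#C[C@]1(O[Li])[C@@H](O[Si](C)(C)C(C)(C)C)C=C[C@H]1O[Si](C)(C)C(C)(C)C | intermediate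
9 | methyl cis-2,5-bis(tert-butyldimethylsilyloxy)-1-(undec-1-yn-1-yl)cyclopent-3-en-1-yl carbonate, carbonate oxygen cis to both silyloxy groups, alkynyl trans (meso) | CCCCCCCCCC#C[C@]1(OC(=O)OC)[C@@H](O[Si](C)(C)C(C)(C)C)C=C[C@H]1O[Si](C)(C)C(C)(C)C | intermediate
10 | cis-3,5-bis(tert-butyldimethylsilyloxy)-4-(undec-1-en-1-ylidene)cyclopent-1-ene, allene diastereomer with the nonyl group of C2′ on the same ring face as the silyloxy groups (meso) | CCCCCCCCCC=C=C1[C@@H](O[Si](C)(C)C(C)(C)C)C=C[C@H]1O[Si](C)(C)C(C)(C)C | intermediate
11 | (E)-4,7-bis(tert-butyldimethylsilyloxy)-2-decylidene-1-oxaspiro[2.4]hept-5-ene, oxirane oxygen trans to both silyloxy groups (allene oxide, not isolated) | CCCCCCCCC/C=C1/O[C@@]12[C@@H](O[Si](C)(C)C(C)(C)C)C=C[C@H]2O[Si](C)(C)C(C)(C)C | intermediate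
12 | spirodiepoxide: 1,4-dioxaspiro[2.2]pentane bearing nonyl on C5 and spiro-fused at C2 to C1 of the cis-2,5-bis(tert-butyldimethylsilyloxy)cyclopent-3-ene, first oxirane oxygen trans to both silyloxy groups (racemic, one enantiomer drawn, not isolated) | CCCCCCCCC[C@H]1O[C@]12O[C@@]23[C@@H](O[Si](C)(C)C(C)(C)C)C=C[C@H]3O[Si](C)(C)C(C)(C)C | intermediate
13 | 1-[cis-2,5-bis(tert-butyldimethylsilyloxy)-1-hydroxycyclopent-3-en-1-yl]-2-iodoundecan-1-one, hydroxyl trans to both silyloxy groups (racemic at C2′, one enantiomer drawn, not isolated) | CCCCCCCCC[C@H](I)C(=O)[C@@]1(O)[C@@H](O[Si](C)(C)C(C)(C)C)C=C[C@H]1O[Si](C)(C)C(C)(C)C | intermediate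
14 | 1-[cis-2,5-bis(tert-butyldimethylsilyloxy)-1-hydroxycyclopent-3-en-1-yl]undecan-1-one, hydroxyl trans to both silyloxy groups (meso) | CCCCCCCCCCC(=O)[C@@]1(O)[C@@H](O[Si](C)(C)C(C)(C)C)C=C[C@H]1O[Si](C)(C)C(C)(C)C | intermediate
15 | 1-(1,2,5-trihydroxycyclopent-3-en-1-yl)undecan-1-one, 2,5-cis with the C1 hydroxyl trans to both (meso) | CCCCCCCCCCC(=O)[C@@]1(O)[C@@H](O)C=C[C@H]1O | intermediate
16 | cis-2-hydroxy-2-undecanoylcyclopent-4-ene-1,3-diyl diacetate, hydroxyl trans to both acetoxy groups (meso) | CCCCCCCCCCC(=O)[C@@]1(O)[C@@H](OC(C)=O)C=C[C@H]1OC(C)=O | target

## Step count and least certain steps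

Total: 8 steps. Longest linear sequence: 8 steps (1 → 16); 6 is commercial and enters at step 4.

**Step 6 (key step).** The likeliest failure is erosion of facial selectivity in the first oxygen transfer, or competing epoxidation of the C3=C4 alkene if oxidant is in excess. The spirodiepoxide could also rearrange before iodide opens it. The fallback sets out from 10 and returns at 14 by osmylation. OsO4 (cat.) with N-methylmorpholine N-oxide in acetone/water should dihydroxylate the C1=C1′ bond from the face away from the silyloxy and nonyl groups. This would give the enediol F1, which tautomerises to the ketol. One [3+2] cycloaddition and a tautomerisation replace oxygen transfer, iodide opening and zinc reduction, and the bulkier oxidant should discriminate the faces more strongly.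

**Step 3.** The likeliest failure is insufficient discrimination between the two alkenes, since both carry two allylic silyloxy groups, leading to over-oxidation. Migration of the β,γ double bond of the ketone into conjugation during work-up is a second risk. The fallback sets out from 4 and returns at 5. Buffered mCPBA (NaHCO3, CH2Cl2, 0 °C), which separates tetra- from disubstituted alkenes far more sharply than ozone, should give the spiro-epoxide F2. H5IO6 in wet THF should then open it at the dimethyl-substituted carbon to the diol F3 and cleave that glycol in the same flask.

**Step 4.** The likeliest failure is deprotonation of 5 at its doubly activated α-positions by the acetylide in competition with addition. Slow acylation of the hindered alkoxide, with silyl transfer as a consequence, is the second risk. The fallback sets out from 5 and 6 and returns at 9. Acetylide 7 is transmetallated with anhydrous CeCl3 to the far less basic alkynylcerium reagent and added to 5. After aqueous quench the free propargylic alcohol F4 is isolated, its epimers separated if both form, and it is acylated in a separate operation (LiN(SiMe3)2, ClCO2Me, THF).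

**Step 5.** The likeliest failures are hydride delivery to C1 (a propargylic C–H alkyne), β-hydride loss from the allenylpalladium intermediate to an enyne, palladium-hydride isomerisation of the allene to a 1,3-diene, or epimerisation of the allenylpalladium species that blurs the configuration of the axis. The fallback sets out from 9 and returns at 10 without any palladium hydride. The monovalent copper hydride [(Ph3P)CuH]6 in toluene/THF should add H–Cu across the alkyne with copper at C1′ and expel the carbonate by β-elimination. This SN2′ reduction is expected to follow the anti course usual for copper-mediated substitutions of propargylic electrophiles. It makes no new compound.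

**Step 7.** The likeliest failure is sluggish cleavage of two silyl ethers flanking a quaternary carbon. Prolonged exposure then risks allylic ionisation or an α-ketol shift, and the free triol is open to retro-aldol cleavage during handling. The fallback sets out from 10 and returns at 16, removing the silyl groups before any sensitive function exists.
- Bu4NF in THF should give the allene diol F5, and Ac2O with pyridine the allene diacetate F6.
- The operations of step 6 applied to F6 should then pass through the allene oxide F7, the spirodiepoxide F8 and the iodo ketone F9 and deliver 16 directly.
- The cost is a smaller steric shield in the oxygen transfer, which then leans more on the nonyl group.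

## Further compounds

F1 | step 6 | (E)-1-[cis-2,5-bis(tert-butyldimethylsilyloxy)-1-hydroxycyclopent-3-en-1-yl]undec-1-en-1-ol, ring hydroxyl trans to both silyloxy groups (enediol, not isolated) | CCCCCCCCC/C=C(/O)[C@@]1(O)[C@@H](O[Si](C)(C)C(C)(C)C)C=C[C@H]1O[Si](C)(C)C(C)(C)C
F2 | step 3 | 4,7-bis(tert-butyldimethylsilyloxy)-2,2-dimethyl-1-oxaspiro[2.4]hept-5-ene, oxirane oxygen trans to both silyloxy groups (meso) | CC1(C)O[C@@]12[C@@H](O[Si](C)(C)C(C)(C)C)C=C[C@H]2O[Si](C)(C)C(C)(C)C
F3 | step 3 | cis-2,5-bis(tert-butyldimethylsilyloxy)-1-(2-hydroxypropan-2-yl)cyclopent-3-en-1-ol, ring hydroxyl trans to both silyloxy groups (not isolated) | CC(C)(O)[C@@]1(O)[C@@H](O[Si](C)(C)C(C)(C)C)C=C[C@H]1O[Si](C)(C)C(C)(C)C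
F4 | step 4 | cis-2,5-bis(tert-butyldimethylsilyloxy)-1-(undec-1-yn-1-yl)cyclopent-3-en-1-ol, hydroxyl cis to both silyloxy groups (meso) | CCCCCCCCCC#C[C@]1(O)[C@@H](O[Si](C)(C)C(C)(C)C)C=C[C@H]1O[Si](C)(C)C(C)(C)C
F0 | step 5 | none | none
F5 | step 7 | cis-2-(undec-1-en-1-ylidene)cyclopent-4-ene-1,3-diol, nonyl group on the hydroxyl face (meso) | CCCCCCCCCC=C=C1[C@@H](O)C=C[C@H]1O
F6 | step 7 | cis-2-(undec-1-en-1-ylidene)cyclopent-4-ene-1,3-diyl diacetate, nonyl group on the acetoxy face (meso) | CCCCCCCCCC=C=C1[C@@H](OC(C)=O)C=C[C@H]1OC(C)=O
F7 | step 7 | (E)-2-decylidene-1-oxaspiro[2.4]hept-5-ene-4,7-diyl diacetate, oxirane oxygen trans to both acetoxy groups (not isolated) | CCCCCCCCC/C=C1/O[C@@]12[C@@H](OC(C)=O)C=C[C@H]2OC(C)=O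
F8 | step 7 | spirodiepoxide of F6: 1,4-dioxaspiro[2.2]pentane bearing nonyl on C5 and spiro-fused at C2 to C1 of the cis-2,5-diacetoxycyclopent-3-ene, first oxirane oxygen trans to both acetoxy groups (racemic, one enantiomer drawn, not isolated) | CCCCCCCCC[C@H]1O[C@]12O[C@@]23[C@@H](OC(C)=O)C=C[C@H]3OC(C)=O
F9 | step 7 | cis-2-hydroxy-2-(2-iodoundecanoyl)cyclopent-4-ene-1,3-diyl diacetate, hydroxyl trans to both acetoxy groups (racemic at C2′, one enantiomer drawn, not isolated) | CCCCCCCCC[C@H](I)C(=O)[C@@]1(O)[C@@H](OC(C)=O)C=C[C@H]1OC(C)=O
A1 | alternative 1 | cyclobut-3-ene-1,2-dione | O=C1C=CC1=O
A2 | alternative 1 | 4-(dodec-1-yn-1-yl)-4-hydroxycyclobut-2-en-1-one (racemic, one enantiomer drawn) | CCCCCCCCCCC#C[C@@]1(O)C=CC1=O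
A3 | alternative 1 | 2-undecylidenecyclopent-4-ene-1,3-dione | CCCCCCCCCCC=C1C(=O)C=CC1=O
A4 | alternative 2 | methyl (Z)-3-(tert-butyldimethylsilyloxy)-2-hydroxy-5-iodo-2-(undec-1-yn-1-yl)pent-4-enoate (racemic, one enantiomer drawn; relative configuration as required for A5) | COC(=O)[C@](O)(C#CCCCCCCCCC)[C@H](O[Si](C)(C)C(C)(C)C)/C=C\I
A5 | alternative 2 | 4-(tert-butyldimethylsilyloxy)-5-hydroxy-5-(undec-1-yn-1-yl)cyclopent-2-en-1-one, hydroxyl trans to silyloxy (racemic, one enantiomer drawn) | CCCCCCCCCC#C[C@@]1(O)C(=O)C=C[C@H]1O[Si](C)(C)C(C)(C)C
A6 | alternative 3 | 1-hydroxydodecan-2-one | CCCCCCCCCCC(=O)CO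
A7 | alternative 3 | (Z)-but-2-enedial | O=C/C=C\C=O
A8 | alternative 3 | 1-(1,2,5-trihydroxycyclopent-3-en-1-yl)undecan-1-one, 2,5-cis with the C1 hydroxyl trans to both (meso; identical with 15) | CCCCCCCCCCC(=O)[C@@]1(O)[C@@H](O)C=C[C@H]1O
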